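**Retrosynthetic overview**

1. The route rests on the (E)-5-ylidene-2(5H)-furanone: ring O1–C2(=O)–C3(Me)=C4–C5 with the exocyclic C5=C6 bond to stereocentre C7 (then C8, C9=C10, C11(Me)=C12, C13, C14, bisfuran). This unit is the enol ester of a C5 ketone, so its less stable geometry (C7 cis to C4) can be fixed on an acyclic lithium dienolate before the ring exists.
2. C10–C11 is cut by an alkenyl–alkenyl Negishi coupling between a head C9=C10 iodide and a tail C11 alkenylzinc made by syn-hydrozirconation of a 2-alkyne; C9=C10 comes from a Takai iodo-olefination of the C9 aldehyde.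
3. The butenolide, the only ring that is made, is closed at C3=C4 by ring-closing metathesis of the (E)-dienol methacrylate; this ester comes from E-selective enolisation and O-acylation of a vinyl ketone (C4–C5 from vinyl Grignard addition to a Weinreb amide), and C7 is bought in methyl hydrogen (R)-3-methylglutarate and carried through the (S)-lactone.
4. Tail: both furans are purchased; the CH2 bridge is made by 3-furyllithium addition to 4-bromofuran-2-carbaldehyde and ionic deoxygenation, and the C13–C14 chain is attached by an alkylzinc Negishi coupling at the furan bromide.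
5. Ring order: furans (bought), then the butenolide in step 6; no ring is formed afterwards.

Key step: step 6

Assumption: methyl hydrogen (R)-3-methylglutarate 1 is taken as a purchasable, enantiopure building block (it is otherwise made by desymmetrising methanolysis of 3-methylglutaric anhydride).

**Route**

Step 1
Reactants: 1 methyl hydrogen (R)-3-methylglutarate [(3R)-5-methoxy-3-methyl-5-oxopentanoic acid]
Product: 3 (S)-4-methyltetrahydro-2H-pyran-2-one, via (S)-5-hydroxy-3-methylpentanoic acid 2 (not isolated)
Conditions: LiEt3BH (3 equiv), THF, −78 → 0 °C; then 2 M HCl, rt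
Reagents that add atoms: none
Why: Chemoselective ester reduction: the first hydride equivalent turns the acid into a lithium carboxylate that is inert to LiEt3BH, the methyl ester is reduced to the primary alcohol and acidification lactonises 2; the stereocentre of 1 is untouched and is (S) in 3 only because the CIP priorities of its two arms are exchanged.

Step 2
Reactants: 3 (S)-4-methyltetrahydro-2H-pyran-2-one
Product: 4 (S)-5-hydroxy-N-methoxy-N,3-dimethylpentanamide
Conditions: MeNH(OMe)·HCl (3 equiv), AlMe3 (3 equiv), CH2Cl2, 0 °C → rt
Reagents that add atoms: N,O-dimethylhydroxylamine hydrochloride, CNOC.Cl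
Why: Weinreb aminolysis of a lactone: the aluminium amide formed in the flask opens the δ-lactone at the acyl carbon, and the stereocentre is remote from the reacting centre.

Step 3
Reactants: 4 (S)-5-hydroxy-N-methoxy-N,3-dimethylpentanamide
Product: 5 (S)-5-(tert-butyldimethylsilyloxy)-N-methoxy-N,3-dimethylpentanamide
Conditions: TBSCl, imidazole, CH2Cl2, 0 °C → rt
Reagents that add atoms: tert-butyldimethylsilyl chloride, CC(C)(C)[Si](C)(C)Cl
Why: Standard imidazole-promoted silylation of a primary alcohol, carried out at once so that the hydroxy amide cannot relactonise.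

Step 4
Reactants: 5 (S)-5-(tert-butyldimethylsilyloxy)-N-methoxy-N,3-dimethylpentanamide; 6 vinylmagnesium bromide
Product: 7 (S)-7-(tert-butyldimethylsilyloxy)-5-methylhept-1-en-3-one
Conditions: 6 (1.5 equiv), THF, −20 → 0 °C; inverse quench into cold 1 M HCl
Reagents that add atoms: none
Why: Weinreb ketone synthesis: the magnesium-chelated tetrahedral adduct survives until the quench and so stops at the ketone, and the acidic inverse quench protonates the liberated N,O-dimethylhydroxylamine before it can add to the vinyl ketone.

Step 5
Reactants: 7 (S)-7-(tert-butyldimethylsilyloxy)-5-methylhept-1-en-3-one; 8 methacrylic anhydride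
Product: 10 (3E,5S)-7-(tert-butyldimethylsilyloxy)-5-methylhepta-1,3-dien-3-yl 2-methylprop-2-enoate, via lithium (E)-dienolate 9 (not isolated)
Conditions: LiTMP (lithium 2,2,6,6-tetramethylpiperidide, from the amine and n-BuLi; 1.1 equiv), LiBr (0.5 equiv), THF, −78 °C, slow addition of 7; then 8 (1.5 equiv), −78 → −40 °C
Reagents that add atoms: none
Why: Kinetic deprotonation at C6 (the only enolisable position, since the vinyl side has no acidic hydrogen) by the hindered LiTMP–LiBr aggregate through a closed six-membered transition state should place the C7 chain trans to the enolate oxygen (E-enolate), slow addition of 7 to the base keeps free enone away from the enolate, and lithium enolates are acylated on oxygen by anhydrides with retention of geometry (enol ester formation).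

Step 6
Reactants: 10 (3E,5S)-7-(tert-butyldimethylsilyloxy)-5-methylhepta-1,3-dien-3-yl 2-methylprop-2-enoate
Product: 11 (S,E)-5-[4-(tert-butyldimethylsilyloxy)-2-methylbutylidene]-3-methylfuran-2(5H)-one
Conditions: second-generation Hoveyda–Grubbs catalyst (H2IMes)Cl2Ru=CH(2-isopropoxyphenyl) (10 mol%, two portions), 1,4-benzoquinone (20 mol%), toluene (5 mM), 80 °C, Ar sparge
Reagents that add atoms: none
Why: Proposed new method: the ruthenium carbene should exchange first with the monosubstituted terminal vinyl group (C4) to give a vinylcarbene, which undergoes intramolecular [2+2] cycloaddition with the 1,1-disubstituted methacrylate alkene and cycloreversion, expelling ethylene and forming the C3=C4 bond; the closest known reaction type is the ring-closing metathesis of allylic methacrylates to α-methylbutenolides with second-generation ruthenium catalysts, extended here from an sp3 carbinol carbon to an sp2 enol carbon. The one ring formed, the butenolide O1–C2–C3–C4–C5, is closed as a five-membered ring in which both carbons of the new double bond are endocyclic. No stereocentre is created: C7 is not touched under these neutral conditions, and the C5=C6 geometry was set in step 5 and is preserved because neither the enol C–O bond nor C5=C6 enters a metallacycle. The step needs retention of the E enol ester geometry and exclusive five-ring closure; the first is secured by the trisubstituted, acyloxy-bearing C5=C6 being a poor partner for the carbene, the second by the absence of any other alkene (the chain ends at C9 as a silyl ether), with high dilution against dimerisation and the benzoquinone against ruthenium hydride isomerisation.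

Step 7
Reactants: 11 (S,E)-5-[4-(tert-butyldimethylsilyloxy)-2-methylbutylidene]-3-methylfuran-2(5H)-one
Product: 12 (S,E)-5-(4-hydroxy-2-methylbutylidene)-3-methylfuran-2(5H)-one
Conditions: HF·pyridine, pyridine, THF, 0 °C → rt
Reagents that add atoms: none
Why: Fluoride desilylation with buffered HF·pyridine cleaves the primary silyl ether without generating alkoxide or free fluoride base, so the acidic C7–H, the C5=C6 geometry and the electrophilic enol lactone are not put at risk.

Step 8
Reactants: 12 (S,E)-5-(4-hydroxy-2-methylbutylidene)-3-methylfuran-2(5H)-one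
Product: 13 (3S,4E)-3-methyl-4-(4-methyl-5-oxofuran-2(5H)-ylidene)butanal
Conditions: Dess–Martin periodinane, CH2Cl2, 0 °C → rt
Reagents that add atoms: none
Why: Dess–Martin oxidation under near-neutral conditions stops at the aldehyde, and C7 is β to the new carbonyl so it cannot epimerise by enolisation.

Step 9
Reactants: 13 (3S,4E)-3-methyl-4-(4-methyl-5-oxofuran-2(5H)-ylidene)butanal
Product: 14 (E)-5-[(2S,4E)-5-iodo-2-methylpent-4-en-1-ylidene]-3-methylfuran-2(5H)-one
Conditions: CrCl2 (8 equiv), CHI3 (3 equiv), THF/1,4-dioxane (1:6), 0 °C → rt, dark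
Reagents that add atoms: iodoform, IC(I)I
Why: Takai iodo-olefination: the geminal dichromium carbenoid formed from CHI3 and divalent chromium adds to the aldehyde and eliminates to the (E)-alkenyl iodide, dioxane as cosolvent favours the E isomer, and CrCl2 should not reduce the dienoate lactone.

Step 10
Reactants: 15 pent-3-yn-1-ol
Product: 16 5-iodopent-2-yne
Conditions: PPh3, I2, imidazole, CH2Cl2, 0 °C → rt
Reagents that add atoms: iodine, II
Why: Appel-type iodination: the alkoxyphosphonium salt of the primary alcohol is displaced by iodide (SN2), and the internal alkyne is inert.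

Step 11
Reactants: 17 3-bromofuran; 18 4-bromofuran-2-carbaldehyde
Product: 20 (4-bromofuran-2-yl)(furan-3-yl)methanol (racemic), via furan-3-yllithium 19 (not isolated)
Conditions: 17 (1.2 equiv), n-BuLi (1.15 equiv), THF, −78 °C; then 18, −78 °C; H2O
Reagents that add atoms: none
Why: Bromine–lithium exchange of 17 at −78 °C gives 19 below the temperature at which it isomerises to the 2-lithio species, and its 1,2-addition to the aldehyde of 18 is faster than exchange at the ring bromide of 18; the new carbinol centre is racemic and is removed in step 12.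

Step 12
Reactants: 20 (4-bromofuran-2-yl)(furan-3-yl)methanol
Product: 21 4-bromo-2-(furan-3-ylmethyl)furan
Conditions: Et3SiH (4 equiv), CF3CO2H, CH2Cl2, −20 → 0 °C
Reagents that add atoms: none
Why: Ionic hydrogenation: acid ionises the carbinol to a cation stabilised by both furan rings and Et3SiH delivers hydride to it, excess silane and low temperature suppress Friedel–Crafts oligomerisation, and the C–Br bond is unaffected.

Step 13
Reactants: 16 5-iodopent-2-yne; 21 4-bromo-2-(furan-3-ylmethyl)furan
Product: 23 2-(furan-3-ylmethyl)-4-(pent-3-yn-1-yl)furan, via pent-3-yn-1-ylzinc iodide 22 (not isolated)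
Conditions: Zn dust, LiCl, THF, 40 °C; then 21, Pd(OAc)2 (2 mol%), SPhos (4 mol%), THF, rt → 50 °C
Reagents that add atoms: none
Why: Direct zinc insertion into the primary iodide followed by a Negishi sp3–sp2 coupling; the bulky electron-rich biarylphosphine speeds oxidative addition into the electron-rich 3-bromofuran and reductive elimination ahead of β-hydride elimination, and the internal alkyne stays intact.

Step 14
Reactants: 23 2-(furan-3-ylmethyl)-4-(pent-3-yn-1-yl)furan; 14 (E)-5-[(2S,4E)-5-iodo-2-methylpent-4-en-1-ylidene]-3-methylfuran-2(5H)-one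
Product: 26 (E)-5-[(2S,4E,6E)-9-[5-(furan-3-ylmethyl)furan-3-yl]-2,6-dimethylnona-4,6-dien-1-ylidene]-3-methylfuran-2(5H)-one, via alkenylzirconocene chloride 24 (not isolated), via alkenylzinc chloride 25 (not isolated)
Conditions: 23 (1.5 equiv), Cp2Zr(H)Cl (1.6 equiv), THF, 50 °C then rt; ZnCl2, THF, 0 °C; then 14 (1.0 equiv), Pd(PPh3)4 (5 mol%), THF, rt, dark
Reagents that add atoms: none
Why: syn-Hydrozirconation of the 2-alkyne with a slight excess of Cp2Zr(H)Cl should equilibrate zirconium to the less hindered methyl-bearing carbon (C11), and transmetalation to zinc and Negishi alkenyl–alkenyl coupling at zerovalent palladium proceed with retention at both partners, so the 9E,11E-diene is formed under conditions mild enough for the enol lactone and C7.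

**Compound list**

1 | methyl hydrogen (R)-3-methylglutarate | COC(=O)C[C@H](C)CC(=O)O | starting material
2 | (S)-5-hydroxy-3-methylpentanoic acid | OC(=O)C[C@@H](C)CCO | intermediate (not isolated)
3 | (S)-4-methyltetrahydro-2H-pyran-2-one | O=C1C[C@@H](C)CCO1 | intermediate
4 | (S)-5-hydroxy-N-methoxy-N,3-dimethylpentanamide | CON(C)C(=O)C[C@@H](C)CCO | intermediate
5 | (S)-5-(tert-butyldimethylsilyloxy)-N-methoxy-N,3-dimethylpentanamide | CON(C)C(=O)C[C@@H](C)CCO[Si](C)(C)C(C)(C)C | intermediate
6 | vinylmagnesium bromide | C=C[Mg]Br | starting material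
7 | (S)-7-(tert-butyldimethylsilyloxy)-5-methylhept-1-en-3-one | C=CC(=O)C[C@@H](C)CCO[Si](C)(C)C(C)(C)C | intermediate
8 | methacrylic anhydride | CC(=C)C(=O)OC(=O)C(C)=C | starting material
9 | lithium (3E,5S)-7-(tert-butyldimethylsilyloxy)-5-methylhepta-1,3-dien-3-olate | C=C/C(O[Li])=C\[C@@H](C)CCO[Si](C)(C)C(C)(C)C | intermediate (not isolated)
10 | (3E,5S)-7-(tert-butyldimethylsilyloxy)-5-methylhepta-1,3-dien-3-yl 2-methylprop-2-enoate | C=C/C(OC(=O)C(C)=C)=C\[C@@H](C)CCO[Si](C)(C)C(C)(C)C | intermediate
11 | (S,E)-5-[4-(tert-butyldimethylsilyloxy)-2-methylbutylidene]-3-methylfuran-2(5H)-one | CC1=C/C(=C\[C@@H](C)CCO[Si](C)(C)C(C)(C)C)OC1=O | intermediate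
12 | (S,E)-5-(4-hydroxy-2-methylbutylidene)-3-methylfuran-2(5H)-one | CC1=C/C(=C\[C@@H](C)CCO)OC1=O | intermediate
13 | (3S,4E)-3-methyl-4-(4-methyl-5-oxofuran-2(5H)-ylidene)butanal | CC1=C/C(=C\[C@@H](C)CC=O)OC1=O | intermediate
14 | (E)-5-[(2S,4E)-5-iodo-2-methylpent-4-en-1-ylidene]-3-methylfuran-2(5H)-one | CC1=C/C(=C\[C@@H](C)C/C=C/I)OC1=O | intermediate
15 | pent-3-yn-1-ol | CC#CCCO | starting material
16 | 5-iodopent-2-yne | CC#CCCI | intermediate
17 | 3-bromofuran | Brc1ccoc1 | starting material
18 | 4-bromofuran-2-carbaldehyde | O=Cc1cc(Br)co1 | starting material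
19 | furan-3-yllithium | [Li]c1ccoc1 | intermediate (not isolated)
20 | (4-bromofuran-2-yl)(furan-3-yl)methanol (racemic) | OC(c1ccoc1)c1cc(Br)co1 | intermediate
21 | 4-bromo-2-(furan-3-ylmethyl)furan | Brc1coc(Cc2ccoc2)c1 | intermediate
22 | pent-3-yn-1-ylzinc iodide | CC#CCC[Zn]I | intermediate (not isolated)
23 | 2-(furan-3-ylmethyl)-4-(pent-3-yn-1-yl)furan | CC#CCCc1coc(Cc2ccoc2)c1 | intermediate
24 | chlorobis(cyclopentadienyl){(E)-5-[5-(furan-3-ylmethyl)furan-3-yl]pent-2-en-2-yl}zirconium | C/C(=C\CCc1coc(Cc2ccoc2)c1)[Zr](Cl)(C1C=CC=C1)C1C=CC=C1 | intermediate (not isolated)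
25 | chloro{(E)-5-[5-(furan-3-ylmethyl)furan-3-yl]pent-2-en-2-yl}zinc | C/C(=C\CCc1coc(Cc2ccoc2)c1)[Zn]Cl | intermediate (not isolated)
26 | (E)-5-[(2S,4E,6E)-9-[5-(furan-3-ylmethyl)furan-3-yl]-2,6-dimethylnona-4,6-dien-1-ylidene]-3-methylfuran-2(5H)-one | CC1=C/C(=C\[C@@H](C)C/C=C/C(C)=C/CCc2coc(Cc3ccoc3)c2)OC1=O | target

**Step count**

Total steps: 14. Longest linear sequence: 10 steps (steps 1–9, then step 14). The tail branch is steps 11–13, with step 10 feeding step 13.

**Steps most likely to fail**

Step 6 (ring-closing metathesis of the dienol methacrylate). The catalyst may be held as an unreactive vinylcarbene on the 2-acyloxydiene, the ester may not reach the rotamer needed for five-ring closure, or intermolecular metathesis and cleavage at C5=C6 may outrun cyclisation.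

Step 5 (E-selective enolisation and O-acylation). The enolate geometry may erode, the vinyl ketone may oligomerise by Michael addition while enolate and enone coexist, or some acylation may occur on carbon. The fallback sets out from 7: deprotonation with LiTMP in the presence of Me3SiCl (internal quench, THF, −78 °C) traps the kinetic enolate at once as (3E,5S)-7-(tert-butyldimethylsilyloxy)-5-methyl-3-(trimethylsilyloxy)hepta-1,3-diene F1, an isolable compound whose geometry can be checked and enriched before use. MeLi (THF, 0 °C) then regenerates the lithium enolate 9 free of amine and enone, and acylation with 8 comes back to the route at 10.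

Step 14 (hydrozirconation and Negishi coupling). Regiocontrol in the hydrozirconation may be incomplete (zirconium at C12 as well as C11), residual hydride may attack the lactone of 14, or slow transmetalation may lead to homocoupling. The fallback sets out from 23: hydrozirconation as before to 24, then quenching with I2 gives the isolable 2-(furan-3-ylmethyl)-4-[(E)-4-iodopent-3-en-1-yl]furan F2, which is freed from its regioisomer. Stannylation (Me3SnSnMe3, Pd(PPh3)4, toluene, 80 °C) gives trimethyl{(E)-5-[5-(furan-3-ylmethyl)furan-3-yl]pent-2-en-2-yl}stannane F3, and a Stille coupling of F3 with 14 (Pd2(dba)3, AsPh3, CuI, N-methylpyrrolidone, rt) comes back to the route at 26 without hydride or zinc reagents.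

**Further compounds**

F1 | step 5 | (3E,5S)-7-(tert-butyldimethylsilyloxy)-5-methyl-3-(trimethylsilyloxy)hepta-1,3-diene | C=C/C(O[Si](C)(C)C)=C\[C@@H](C)CCO[Si](C)(C)C(C)(C)C
F2 | step 14 | 2-(furan-3-ylmethyl)-4-[(E)-4-iodopent-3-en-1-yl]furan | C/C(I)=C\CCc1coc(Cc2ccoc2)c1
F3 | step 14 | trimethyl{(E)-5-[5-(furan-3-ylmethyl)furan-3-yl]pent-2-en-2-yl}stannane | C/C(=C\CCc1coc(Cc2ccoc2)c1)[Sn](C)(C)C
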